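**Retrosynthetic overview**
1. Target 25 comes from selective C-8 methacrylation of the macrocyclic 8,9-diol 23, itself from acetonide 22.
2. The ten-membered carbocycle is closed last, by ring-closing metathesis (C-4=C-5) between the furanone isopropenyl group and the lactone vinyl group of 21 (key step).
3. The 3(2H)-furanone comes from a γ-hydroxy ynone, made by acyl Sonogashira coupling of alkyne 16 with methacryloyl chloride and cyclised with gold.
4. The cis α-methylene-γ-lactone comes from a zinc Barbier allylation of acrolein with the Morita–Baylis–Hillman-derived (Z)-bromide 12.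
5. C-8 and C-9 come from 5-deoxy-D-ribose; C-10 is set by chelation-controlled ethynylation of methyl ketone 4. Ring order: dioxolane (temporary), lactone, furanone, carbocycle.

Assumption: germacrane-type locants are used (C-1 ketone, C-3–O–C-10 bridge, C-6 lactone oxygen, C-8 ester, C-9 hydroxyl, C-11=C-13 methylene); read this way the given SMILES is (4Z,6S,7S,8S,9S,10R) with a cis-fused lactone.

**Route**

Step 1
Reactants: 1 5-deoxy-D-ribose
Product: 2 5-deoxy-2,3-O-isopropylidene-D-ribofuranose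
Conditions: Me2C(OMe)2, TsOH·H2O (cat.), acetone, rt
Reagents that add atoms: 2,2-dimethoxypropane, COC(C)(C)OC
Why: Acid-catalysed acetonide formation (transacetalisation) ties up the cis-2,3-diol and leaves the lactol free; no stereocentre is touched, and sugar C-2/C-3 become C-8/C-9 of the target.

Step 2
Reactants: 2 5-deoxy-2,3-O-isopropylidene-D-ribofuranose
Product: 3 (1R)-1-[(4R,5S)-2,2-dimethyl-5-vinyl-1,3-dioxolan-4-yl]ethanol
Conditions: Ph3PCH3Br, KOtBu, THF, 0 °C to reflux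
Reagents that add atoms: methyltriphenylphosphonium bromide, C[P+](c1ccccc1)(c1ccccc1)c1ccccc1.[Br-]
Why: Wittig methylenation of the open hydroxy-aldehyde form of the lactol gives the terminal alkene and frees the C-4 hydroxyl (future C-10) without touching C-8/C-9.

Step 3
Reactants: 3 (1R)-1-[(4R,5S)-2,2-dimethyl-5-vinyl-1,3-dioxolan-4-yl]ethanol
Product: 4 1-[(4S,5S)-2,2-dimethyl-5-vinyl-1,3-dioxolan-4-yl]ethanone
Conditions: Dess–Martin periodinane, CH2Cl2, 0 °C to rt
Reagents that add atoms: none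
Why: Dess–Martin oxidation gives the methyl ketone under non-basic conditions, so the cis-dioxolane α-centre is not epimerised.

Step 4
Reactants: 4 1-[(4S,5S)-2,2-dimethyl-5-vinyl-1,3-dioxolan-4-yl]ethanone
Product: 5 (2S)-2-[(4S,5S)-2,2-dimethyl-5-vinyl-1,3-dioxolan-4-yl]but-3-yn-2-ol
Conditions: HC≡CMgBr, THF, −78 to −20 °C; then H2O
Reagents that add atoms: ethynylmagnesium bromide, C#C[Mg]Br
Why: Chelation-controlled (Cram-chelate) Grignard addition: magnesium bridges the carbonyl and the α-dioxolane oxygen and the acetylide attacks anti to the ring C–C bond, which sets C-10 (S here, R once C-1 becomes a carbonyl).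

Step 5
Reactants: 5 (2S)-2-[(4S,5S)-2,2-dimethyl-5-vinyl-1,3-dioxolan-4-yl]but-3-yn-2-ol
Product: 6 triethyl{[(2S)-2-[(4S,5S)-2,2-dimethyl-5-vinyl-1,3-dioxolan-4-yl]but-3-yn-2-yl]oxy}silane
Conditions: Et3SiOTf, 2,6-lutidine, CH2Cl2, −78 to 0 °C
Reagents that add atoms: triethylsilyl trifluoromethanesulfonate, CC[Si](CC)(CC)OS(=O)(=O)C(F)(F)F
Why: Silyl triflate silylation caps the hindered tertiary alcohol so that the aldehyde made next cannot close to a lactol.

Step 6
Reactants: 6 triethyl{[(2S)-2-[(4S,5S)-2,2-dimethyl-5-vinyl-1,3-dioxolan-4-yl]but-3-yn-2-yl]oxy}silane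
Product: 8 (4R,5S)-2,2-dimethyl-5-[(2S)-2-(triethylsilyloxy)but-3-yn-2-yl]-1,3-dioxolane-4-carbaldehyde, via ozonide 7 (not isolated)
Conditions: O3, CH2Cl2, −78 °C (Sudan Red 7B end point); then PPh3, −78 °C to rt
Reagents that add atoms: ozone, O=[O+][O-]
Why: Ozonolysis with reductive work-up cleaves the vinyl group much faster than the terminal alkyne and gives the C-7 aldehyde with C-8 unchanged.

Step 7
Reactants: 8 (4R,5S)-2,2-dimethyl-5-[(2S)-2-(triethylsilyloxy)but-3-yn-2-yl]-1,3-dioxolane-4-carbaldehyde; 9 methyl acrylate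
Product: 10 methyl 2-{hydroxy[(4S,5S)-2,2-dimethyl-5-[(2S)-2-(triethylsilyloxy)but-3-yn-2-yl]-1,3-dioxolan-4-yl]methyl}prop-2-enoate (both carbinol epimers)
Conditions: DABCO (1 equiv), neat 9 (excess), rt, 3 d
Reagents that add atoms: none
Why: The Morita–Baylis–Hillman reaction joins the acrylate α-carbon (C-11) to C-7; the carbinol epimer ratio does not matter because this centre is transposed in step 8.

Step 8
Reactants: 10 methyl 2-{hydroxy[(4S,5S)-2,2-dimethyl-5-[(2S)-2-(triethylsilyloxy)but-3-yn-2-yl]-1,3-dioxolan-4-yl]methyl}prop-2-enoate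
Product: 12 methyl (2Z)-2-(bromomethyl)-3-{(4S,5S)-2,2-dimethyl-5-[(2S)-2-(triethylsilyloxy)but-3-yn-2-yl]-1,3-dioxolan-4-yl}prop-2-enoate, via mesylate 11 (not isolated)
Conditions: MsCl, Et3N, CH2Cl2, −20 °C; then LiBr, THF, 0 °C to rt
Reagents that add atoms: methanesulfonyl chloride, CS(=O)(=O)Cl; lithium bromide, [Li+].[Br-]
Why: Mesylation followed by SN2′ displacement with bromide (allylic transposition) gives the thermodynamically preferred (Z)-2-(bromomethyl)enoate.

Step 9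
Reactants: 12 methyl (2Z)-2-(bromomethyl)-3-{(4S,5S)-2,2-dimethyl-5-[(2S)-2-(triethylsilyloxy)but-3-yn-2-yl]-1,3-dioxolan-4-yl}prop-2-enoate; 13 acrolein
Product: 16 (4S,5S)-4-{(4S,5S)-2,2-dimethyl-5-[(2S)-2-(triethylsilyloxy)but-3-yn-2-yl]-1,3-dioxolan-4-yl}-3-methylidene-5-vinyloxolan-2-one, via allylzinc bromide 14 (not isolated), via syn hydroxy ester 15 (not isolated)
Conditions: Zn dust, THF/sat. aq. NH4Cl (2:1), 0 °C to rt
Reagents that add atoms: zinc, [Zn]
Why: Zinc Barbier allylation through a chair transition state gives the syn adduct and hence the cis-lactone (C-6), while allylic strain holds H-8 in the alkene plane so the aldehyde adds anti to the bulky C-9 branch of the cis-dioxolane (C-7), and the alkoxide lactonises in situ.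

Step 10
Reactants: 16 (4S,5S)-4-{(4S,5S)-2,2-dimethyl-5-[(2S)-2-(triethylsilyloxy)but-3-yn-2-yl]-1,3-dioxolan-4-yl}-3-methylidene-5-vinyloxolan-2-one; 17 methacryloyl chloride
Product: 18 (4S,5S)-4-{(4S,5S)-2,2-dimethyl-5-[(2S)-6-methyl-5-oxo-2-(triethylsilyloxy)hept-6-en-3-yn-2-yl]-1,3-dioxolan-4-yl}-3-methylidene-5-vinyloxolan-2-one
Conditions: Pd(PPh3)2Cl2 (2 mol %), CuI (4 mol %), Et3N, THF, rt
Reagents that add atoms: none
Why: Acyl Sonogashira coupling of the terminal alkyne with the acid chloride gives the cross-conjugated ynone under conditions that leave the lactone and both alkenes alone.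

Step 11
Reactants: 18 (4S,5S)-4-{(4S,5S)-2,2-dimethyl-5-[(2S)-6-methyl-5-oxo-2-(triethylsilyloxy)hept-6-en-3-yn-2-yl]-1,3-dioxolan-4-yl}-3-methylidene-5-vinyloxolan-2-one
Product: 19 (4S,5S)-4-{(4S,5S)-5-[(2S)-2-hydroxy-6-methyl-5-oxohept-6-en-3-yn-2-yl]-2,2-dimethyl-1,3-dioxolan-4-yl}-3-methylidene-5-vinyloxolan-2-one
Conditions: HF·pyridine, pyridine/THF, 0 °C
Reagents that add atoms: none
Why: Fluoride-mediated desilylation frees the tertiary C-10 hydroxyl that becomes the furanone ring oxygen.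

Step 12
Reactants: 19 (4S,5S)-4-{(4S,5S)-5-[(2S)-2-hydroxy-6-methyl-5-oxohept-6-en-3-yn-2-yl]-2,2-dimethyl-1,3-dioxolan-4-yl}-3-methylidene-5-vinyloxolan-2-one
Product: 21 (4S,5S)-4-{(4S,5S)-2,2-dimethyl-5-[(2R)-2-methyl-3-oxo-5-(prop-1-en-2-yl)-2,3-dihydrofuran-2-yl]-1,3-dioxolan-4-yl}-3-methylidene-5-vinyloxolan-2-one, via hydroxy diketone 20 (not isolated)
Conditions: [(4-CF3C6H4)3P]AuCl (5 mol %), AgOTf (5 mol %), wet toluene, rt
Reagents that add atoms: water, O
Why: Gold-catalysed alkyne hydration and cyclodehydration (a formal cycloisomerisation of the γ-hydroxy ynone) gives the 3(2H)-furanone, and because the C-10–O bond is never broken the stereocentre is retained.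

Step 13
Reactants: 21 (4S,5S)-4-{(4S,5S)-2,2-dimethyl-5-[(2R)-2-methyl-3-oxo-5-(prop-1-en-2-yl)-2,3-dihydrofuran-2-yl]-1,3-dioxolan-4-yl}-3-methylidene-5-vinyloxolan-2-one
Product: 22 (4Z,6S,7S,8S,9S,10R)-8,9-(isopropylidenedioxy)-1-oxo-3,10-epoxygermacra-2,4,11(13)-trien-12,6-olide
Conditions: second-generation Grubbs catalyst (15 mol %, two portions), toluene (0.5 mM), 80 °C
Reagents that add atoms: none
Why: Ring-closing metathesis, in which the catalyst loads on the unhindered vinyl group and closes onto the isopropenyl group; the furanone-bridged ten-membered ring can only hold the ring-cis (4Z) alkene, and loss of ethylene drives the reaction.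

Step 14
Reactants: 22 (4Z,6S,7S,8S,9S,10R)-8,9-(isopropylidenedioxy)-1-oxo-3,10-epoxygermacra-2,4,11(13)-trien-12,6-olide
Product: 23 (4Z,6S,7R,8S,9S,10R)-8,9-dihydroxy-1-oxo-3,10-epoxygermacra-2,4,11(13)-trien-12,6-olide
Conditions: CF3CO2H/H2O (4:1), 0 °C
Reagents that add atoms: none
Why: Acid-catalysed acetal hydrolysis releases the cis-8,9-diol; the furanone, lactone and alkenes are stable to cold aqueous acid.

Step 15
Reactants: 23 (4Z,6S,7R,8S,9S,10R)-8,9-dihydroxy-1-oxo-3,10-epoxygermacra-2,4,11(13)-trien-12,6-olide; 24 methacrylic anhydride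
Product: 25 (4Z,6S,7S,8S,9S,10R)-9-hydroxy-8-(methacryloyloxy)-1-oxo-3,10-epoxygermacra-2,4,11(13)-trien-12,6-olide (CNP0252578.5)
Conditions: DMAP (cat.), pyridine/CH2Cl2, −40 to −20 °C, 1.05 equiv of 24
Reagents that add atoms: none
Why: DMAP-catalysed esterification at low temperature goes to the less hindered C-8 hydroxyl, since the C-9 hydroxyl is neopentylic next to the quaternary C-10.

**Compound list**
1 | 5-deoxy-D-ribose (furanose form, anomer mixture) | C[C@H]1OC(O)[C@H](O)[C@@H]1O | starting material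
2 | 5-deoxy-2,3-O-isopropylidene-D-ribofuranose | C[C@H]1OC(O)[C@@H]2OC(C)(C)O[C@H]12 | intermediate
3 | (1R)-1-[(4R,5S)-2,2-dimethyl-5-vinyl-1,3-dioxolan-4-yl]ethanol | C=C[C@@H]1OC(C)(C)O[C@@H]1[C@@H](C)O | intermediate
4 | 1-[(4S,5S)-2,2-dimethyl-5-vinyl-1,3-dioxolan-4-yl]ethanone | C=C[C@@H]1OC(C)(C)O[C@@H]1C(C)=O | intermediate
5 | (2S)-2-[(4S,5S)-2,2-dimethyl-5-vinyl-1,3-dioxolan-4-yl]but-3-yn-2-ol | C=C[C@@H]1OC(C)(C)O[C@@H]1[C@@](C)(O)C#C | intermediate
6 | triethyl{[(2S)-2-[(4S,5S)-2,2-dimethyl-5-vinyl-1,3-dioxolan-4-yl]but-3-yn-2-yl]oxy}silane | C=C[C@@H]1OC(C)(C)O[C@@H]1[C@@](C)(O[Si](CC)(CC)CC)C#C | intermediate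
7 | ozonide: 3-{(4R,5S)-2,2-dimethyl-5-[(2S)-2-(triethylsilyloxy)but-3-yn-2-yl]-1,3-dioxolan-4-yl}-1,2,4-trioxolane (epimers at the trioxolane carbon) | C1OOC(O1)[C@@H]2OC(C)(C)O[C@@H]2[C@@](C)(O[Si](CC)(CC)CC)C#C | intermediate
8 | (4R,5S)-2,2-dimethyl-5-[(2S)-2-(triethylsilyloxy)but-3-yn-2-yl]-1,3-dioxolane-4-carbaldehyde | O=C[C@@H]1OC(C)(C)O[C@@H]1[C@@](C)(O[Si](CC)(CC)CC)C#C | intermediate
9 | methyl acrylate | C=CC(=O)OC | starting material
10 | methyl 2-{hydroxy[(4S,5S)-2,2-dimethyl-5-[(2S)-2-(triethylsilyloxy)but-3-yn-2-yl]-1,3-dioxolan-4-yl]methyl}prop-2-enoate (both carbinol epimers) | C=C(C(=O)OC)C(O)[C@@H]1OC(C)(C)O[C@@H]1[C@@](C)(O[Si](CC)(CC)CC)C#C | intermediate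
11 | mesylate of 10 | C=C(C(=O)OC)C(OS(C)(=O)=O)[C@@H]1OC(C)(C)O[C@@H]1[C@@](C)(O[Si](CC)(CC)CC)C#C | intermediate
12 | methyl (2Z)-2-(bromomethyl)-3-{(4S,5S)-2,2-dimethyl-5-[(2S)-2-(triethylsilyloxy)but-3-yn-2-yl]-1,3-dioxolan-4-yl}prop-2-enoate | BrC/C(=C\[C@@H]1OC(C)(C)O[C@@H]1[C@@](C)(O[Si](CC)(CC)CC)C#C)C(=O)OC | intermediate
13 | acrolein | C=CC=O | starting material
14 | allylzinc bromide from 12 (bromozinc in place of bromine) | Br[Zn]C/C(=C\[C@@H]1OC(C)(C)O[C@@H]1[C@@](C)(O[Si](CC)(CC)CC)C#C)C(=O)OC | intermediate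
15 | methyl (3S,4S)-3-{(4S,5S)-2,2-dimethyl-5-[(2S)-2-(triethylsilyloxy)but-3-yn-2-yl]-1,3-dioxolan-4-yl}-4-hydroxy-2-methylidenehex-5-enoate | C=C[C@H](O)[C@H](C(=C)C(=O)OC)[C@@H]1OC(C)(C)O[C@@H]1[C@@](C)(O[Si](CC)(CC)CC)C#C | intermediate
16 | (4S,5S)-4-{(4S,5S)-2,2-dimethyl-5-[(2S)-2-(triethylsilyloxy)but-3-yn-2-yl]-1,3-dioxolan-4-yl}-3-methylidene-5-vinyloxolan-2-one | C=C[C@@H]1OC(=O)C(=C)[C@@H]1[C@@H]2OC(C)(C)O[C@@H]2[C@@](C)(O[Si](CC)(CC)CC)C#C | intermediate
17 | methacryloyl chloride | C=C(C)C(Cl)=O | starting material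
18 | (4S,5S)-4-{(4S,5S)-2,2-dimethyl-5-[(2S)-6-methyl-5-oxo-2-(triethylsilyloxy)hept-6-en-3-yn-2-yl]-1,3-dioxolan-4-yl}-3-methylidene-5-vinyloxolan-2-one | C=C[C@@H]1OC(=O)C(=C)[C@@H]1[C@@H]2OC(C)(C)O[C@@H]2[C@@](C)(O[Si](CC)(CC)CC)C#CC(=O)C(C)=C | intermediate
19 | (4S,5S)-4-{(4S,5S)-5-[(2S)-2-hydroxy-6-methyl-5-oxohept-6-en-3-yn-2-yl]-2,2-dimethyl-1,3-dioxolan-4-yl}-3-methylidene-5-vinyloxolan-2-one | C=C[C@@H]1OC(=O)C(=C)[C@@H]1[C@@H]2OC(C)(C)O[C@@H]2[C@@](C)(O)C#CC(=O)C(C)=C | intermediate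
20 | (4S,5S)-4-{(4S,5S)-5-[(2R)-2-hydroxy-6-methyl-3,5-dioxohept-6-en-2-yl]-2,2-dimethyl-1,3-dioxolan-4-yl}-3-methylidene-5-vinyloxolan-2-one | C=C[C@@H]1OC(=O)C(=C)[C@@H]1[C@@H]2OC(C)(C)O[C@@H]2[C@@](C)(O)C(=O)CC(=O)C(C)=C | intermediate
21 | (4S,5S)-4-{(4S,5S)-2,2-dimethyl-5-[(2R)-2-methyl-3-oxo-5-(prop-1-en-2-yl)-2,3-dihydrofuran-2-yl]-1,3-dioxolan-4-yl}-3-methylidene-5-vinyloxolan-2-one | C=C[C@@H]1OC(=O)C(=C)[C@@H]1[C@@H]2OC(C)(C)O[C@@H]2[C@@]3(C)OC(=CC3=O)C(C)=C | intermediate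
22 | (4Z,6S,7S,8S,9S,10R)-8,9-(isopropylidenedioxy)-1-oxo-3,10-epoxygermacra-2,4,11(13)-trien-12,6-olide | CC1(C)O[C@H]2[C@H]3C(=C)C(=O)O[C@H]3/C=C(/C)C3=CC(=O)[C@](C)(O3)[C@H]2O1 | intermediate
23 | (4Z,6S,7R,8S,9S,10R)-8,9-dihydroxy-1-oxo-3,10-epoxygermacra-2,4,11(13)-trien-12,6-olide | O[C@H]1[C@H]2C(=C)C(=O)O[C@H]2/C=C(/C)C2=CC(=O)[C@](C)(O2)[C@H]1O | intermediate
24 | methacrylic anhydride | C=C(C)C(=O)OC(=O)C(C)=C | starting material
25 | (4Z,6S,7S,8S,9S,10R)-9-hydroxy-8-(methacryloyloxy)-1-oxo-3,10-epoxygermacra-2,4,11(13)-trien-12,6-olide | C=C(C)C(=O)O[C@H]1[C@H]2C(=C)C(=O)O[C@H]2/C=C(/C)C2=CC(=O)[C@](C)(O2)[C@H]1O | target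

**Step count**
Total step count: 15. Longest linear sequence: 15 (1 to 25). The route is linear from 1: the four other carbon inputs 9, 13, 17 and 24 are bought and each enters in a single step, so no steps lie off the main line. I found no stereochemically reliable way to split the C-6 to C-10 core into two multi-step fragments.

**Three steps most likely to fail**

Step 9 (Barbier lactone annulation). The C-7 configuration rests on a steric model (attack anti to the C-9 branch with H-8 in plane), and the allylzinc carries a δ-oxygen that could be lost by 1,4-elimination. Fallback: replace the allylzinc by a covalent allylboron reagent that reacts through a tight, closed transition state and cannot eliminate. It sets out from 10: acetylation (Ac2O, DMAP, pyridine) gives the allylic acetate F1. SN2′-type borylation with B2pin2 and catalytic Pd2(dba)3 in toluene gives the 2-(methoxycarbonyl)allylboronate F2. Heating F2 with acrolein 13 in toluene, then a trace of TsOH, gives the cis-lactone and comes back to the route at 16.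

Step 13 (ring-closing metathesis). A strained ten-membered ring with a trisubstituted, conjugated alkene may give oligomers or stall, and the cis-fused dioxolane fixes the C-8–C-9 dihedral in a way that may not suit closure. Fallback: change the metathesis substrate by inverting the order of ring closure and deprotection. It sets out from 21: acetonide hydrolysis (CF3CO2H/H2O, 0 °C) gives the seco-diol F3, in which the C-8–C-9 bond can rotate freely. Metathesis of F3 (same ruthenium catalyst family, toluene, high dilution) gives the macrocyclic diol directly and comes back to the route at 23, so step 14 is skipped.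

Step 15 (regioselective methacrylation). The two secondary hydroxyls are cis and adjacent, so mixtures, bis-acylation or 8-to-9 acyl migration are possible. Fallback: use tin-directed acylation instead of relying on sterics alone. It sets out from 23: Bu2SnO in refluxing toluene with removal of water gives the dibutylstannylene acetal F4. Treating F4 with methacryloyl chloride 17 at −20 °C delivers the acyl group to the less hindered O-8 and comes back to the route at 25.

**Further compounds**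
F1 | step 9 | methyl 2-{acetoxy[(4S,5S)-2,2-dimethyl-5-[(2S)-2-(triethylsilyloxy)but-3-yn-2-yl]-1,3-dioxolan-4-yl]methyl}prop-2-enoate | C=C(C(=O)OC)C(OC(C)=O)[C@@H]1OC(C)(C)O[C@@H]1[C@@](C)(O[Si](CC)(CC)CC)C#C
F2 | step 9 | methyl (2E)-3-{(4S,5S)-2,2-dimethyl-5-[(2S)-2-(triethylsilyloxy)but-3-yn-2-yl]-1,3-dioxolan-4-yl}-2-[(4,4,5,5-tetramethyl-1,3,2-dioxaborolan-2-yl)methyl]prop-2-enoate | CC1(C)OB(C/C(=C\[C@@H]2OC(C)(C)O[C@@H]2[C@@](C)(O[Si](CC)(CC)CC)C#C)C(=O)OC)OC1(C)C
F3 | step 13 | (4R,5S)-4-{(1S,2S)-1,2-dihydroxy-2-[(2R)-2-methyl-3-oxo-5-(prop-1-en-2-yl)-2,3-dihydrofuran-2-yl]ethyl}-3-methylidene-5-vinyloxolan-2-one | C=C[C@@H]1OC(=O)C(=C)[C@@H]1[C@H](O)[C@H](O)[C@@]2(C)OC(=CC2=O)C(C)=C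
F4 | step 15 | 8,9-O-dibutylstannylene acetal of 23 | CCCC[Sn]1(CCCC)O[C@H]2[C@H]3C(=C)C(=O)O[C@H]3/C=C(/C)C3=CC(=O)[C@](C)(O3)[C@H]2O1
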